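**Retrosynthetic overview**
1. The ArCH2Ar bridge is cut last. Fully substituted ring B carries the bridge carbon as a dimethylaminomethyl group (an ortho-quinone methide precursor, CH2 from formaldehyde), and the one free CH of ring A captures it.
2. The strategy rests on this feature: ring A is a benzene with oxygen on three alternate carbons and a C-butanoyl group between two of them, which is a cyclised tetraketide. One phenolic carbon, the neighbouring ring carbon, the benzylic CH2, the carbinol CH and the carbinol oxygen are the C(=O), C-alpha, C-beta, C-gamma and ring O of a gamma-butyrolactone.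
3. Ring A is therefore opened between the butanoyl-bearing carbon and that phenolic carbon (Claisen), back to an alpha-(3,5-dioxooctanoyl) lactone. Its ring opening releases the (R)-alcohol.
4. The chain is grown on (R)-5-isopropenyl-gamma-butyrolactone (from the D-glutamic-acid-derived lactone acid) by alpha-acetylation and dianion acylation with a ketal-masked 3-oxohexanoyl amide. Ring B comes from 2-methylphloroglucinol by acetylation, mono-O-methylation and aminomethylation.
5. Ring order: the lactone is bought, the carbocycle of ring A is closed as the lactone opens, ring B is an existing benzene, and the two rings are joined in the last step.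

Key step: step 9

Remark: for the open chain the numbering C1 (lactone carbonyl), C2 (lactone alpha-carbon), C3/C5/C7 (chain carbonyls), C4/C6 (chain methylenes) is used. The lactone alpha-carbon of 5, 9 and 10 is enolised and ends as an aromatic carbon, so it is drawn without configuration. Compounds 1, 6 and 13 are taken as purchasable.

**Route**

Step 1
Reactants: 1 (R)-5-oxotetrahydrofuran-2-carboxylic acid
Product: 2 (R)-5-oxotetrahydrofuran-2-carbonyl chloride
Conditions: (COCl)2 (1.2 equiv), DMF (cat.), CH2Cl2, 0 °C to rt; volatiles removed, used directly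
Reagents that add atoms: oxalyl chloride, O=C(Cl)C(=O)Cl
Why: Conversion of the acid into the acyl chloride through the catalytic chloroiminium (Vilsmeier-type) species is neutral and amine-free, so neither ketene formation at the alpha-oxygenated stereocentre nor lactone opening is expected and the (R) centre is carried through.

Step 2
Reactants: 2 (R)-5-oxotetrahydrofuran-2-carbonyl chloride
Product: 3 (R)-5-acetyldihydrofuran-2(3H)-one
Conditions: Me2CuLi (1.2 equiv, from MeLi and CuI), Et2O, −78 °C; aq NH4Cl
Reagents that add atoms: lithium dimethylcuprate, [Li+].C[Cu-]C (prepared from methyllithium, [Li]C, and CuI)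
Why: Acyl substitution of an acid chloride by a lithium diorganocuprate should stop at the ketone at −78 °C, because the cuprate adds neither to the new ketone nor to the lactone and is too weakly basic to enolise the alpha-acyloxy ketone.

Step 3
Reactants: 3 (R)-5-acetyldihydrofuran-2(3H)-one
Product: 4 (R)-5-(prop-1-en-2-yl)dihydrofuran-2(3H)-one
Conditions: Zn, CH2Br2, TiCl4, THF, 0 °C (preformed reagent); then 3 in CH2Cl2, 0 °C to rt
Reagents that add atoms: dibromomethane, BrCBr
Why: The Takai–Lombardo methylenation uses a non-basic zinc–titanium methylene reagent that converts ketones but not lactones into alkenes and spares enolisable alpha-stereocentres, which is what the alpha-acyloxy ketone requires.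

Step 4
Reactants: 4 (R)-5-(prop-1-en-2-yl)dihydrofuran-2(3H)-one
Product: 5 (5R)-3-acetyl-5-(prop-1-en-2-yl)dihydrofuran-2(3H)-one (C3 epimers and enol)
Conditions: LiN(iPr)2 (1.15 equiv), THF, −78 °C; MeC(O)N(OMe)Me (1.3 equiv), −78 to −30 °C; cold 1 M HCl
Reagents that add atoms: N-methoxy-N-methylacetamide, CC(=O)N(C)OC
Why: Crossed Claisen-type C-acylation of a lactone lithium enolate with an N-methoxy-N-methylamide gives a chelated tetrahedral adduct that should persist until the acid quench, so the acidic beta-keto lactone never meets unreacted enolate and O-acylation is avoided; the new C3 centre is uncontrolled and irrelevant because it enolises and later becomes an aromatic carbon.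

Step 5
Reactants: 6 ethyl 3-oxohexanoate
Product: 7 ethyl 2-(2-propyl-1,3-dioxolan-2-yl)acetate
Conditions: HOCH2CH2OH (3 equiv), pTsOH·H2O (cat.), toluene, reflux, azeotropic removal of water
Reagents that add atoms: ethylene glycol, OCCO
Why: Acid-catalysed ketalisation with removal of water masks the ketone of the beta-keto ester as a dioxolane, which removes the 1,3-dicarbonyl acidity that would otherwise quench the dianion used in step 7.

Step 6
Reactants: 7 ethyl 2-(2-propyl-1,3-dioxolan-2-yl)acetate
Product: 8 N-methoxy-N-methyl-2-(2-propyl-1,3-dioxolan-2-yl)acetamide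
Conditions: MeNH(OMe)·HCl (1.5 equiv), iPrMgCl (3.0 equiv), THF, −20 to 0 °C; aq NH4Cl
Reagents that add atoms: N,O-dimethylhydroxylamine hydrochloride, CNOC.Cl
Why: Aminolysis of the ester by the chloromagnesium amide of N,O-dimethylhydroxylamine, generated in the flask, is the standard conversion of an enolisable ester into an N-methoxy-N-methylamide and should leave the base-stable dioxolane intact.

Step 7
Reactants: 5 (5R)-3-acetyl-5-(prop-1-en-2-yl)dihydrofuran-2(3H)-one; 8 N-methoxy-N-methyl-2-(2-propyl-1,3-dioxolan-2-yl)acetamide
Product: 9 (5R)-3-[3-oxo-4-(2-propyl-1,3-dioxolan-2-yl)butanoyl]-5-(prop-1-en-2-yl)dihydrofuran-2(3H)-one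
Conditions: 5, LiN(iPr)2 (2.2 equiv), THF, −78 to 0 °C; 8 (1.0 equiv), −78 to 0 °C; AcOH, then pH 6 buffer
Reagents that add atoms: none
Why: The gamma-acylation of a 1,3-dicarbonyl dianion (Claisen-type condensation) takes place at the terminal carbanion formed in the second deprotonation, and the N-methoxy-N-methylamide gives a stable chelate instead of a more acidic triketone in the flask, so one equivalent of the acyl donor should suffice while the lactone carbonyl is shielded as part of the enolate.

Step 8
Reactants: 9 (5R)-3-[3-oxo-4-(2-propyl-1,3-dioxolan-2-yl)butanoyl]-5-(prop-1-en-2-yl)dihydrofuran-2(3H)-one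
Product: 10 (5R)-3-(3,5-dioxooctanoyl)-5-(prop-1-en-2-yl)dihydrofuran-2(3H)-one (enol mixture)
Conditions: 1 M aq HCl, THF, 0 °C to rt, monitored; neutral extraction, used crude
Reagents that add atoms: water, O
Why: Acid-catalysed ketal hydrolysis under dilute, cold conditions should free the C7 ketone without the cyclodehydration of the 1,3,5-triketone to a 4-pyranone or the acid-induced opening of the acyl lactone that hot or strong acid would cause.

Step 9
Reactants: 10 (5R)-3-(3,5-dioxooctanoyl)-5-(prop-1-en-2-yl)dihydrofuran-2(3H)-one
Product: 12 1-{2,4,6-trihydroxy-3-[(2R)-2-hydroxy-3-methylbut-3-en-1-yl]phenyl}butan-1-one, via 2-acylcyclohexane-1,3,5-trione 11 (not isolated)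
Conditions: Mg(OMe)2 (5 equiv), MeOH, reflux, Ar; then 0 °C, 1 M HCl to pH 5
Reagents that add atoms: none
Why: Proposed new method: Mg(OMe)2 should turn the tricarbonyl chain into a magnesium-chelated polyenolate in which the carbanion at the doubly activated methylene C6 adds to the lactone carbonyl C1, the tetrahedral intermediate expels the ring oxygen as the side-chain alkoxide to give trione 11, and 11 enolises irreversibly to the aromatic triol. The closest known reaction type is the base- or Mg(OMe)2-mediated Claisen cyclisation of 3,5,7-trioxoalkanoic esters and of their 2-pyranone forms to acylphloroglucinols; what is new is the alkyl substituent at C2 and a gamma-lactone as the ester, whose leaving group stays attached. The six-membered carbocycle of ring A closes in a 6-exo-trig mode (C6 onto C1), and the five-membered lactone opens in the same event. No stereocentre is formed, since the sp3 ring carbons of 11 are lost on enolisation, and the (R)-carbinol is untouched because only its O–acyl bond is cleaved, not the bond between oxygen and the stereogenic carbon. The step needs the C6-to-C1 Claisen mode to win over the C2-to-C7 aldol mode and over O-cyclisation to pyranones: the aldol mode would build a quaternary spiro carbon at C2 that cannot aromatise and so stays reversible, whereas chelation by magnesium holds the chain folded for C-attack and aromatisation drains the Claisen channel. If methoxide first opens the lactone to the methyl ester, that ester is the classical substrate and should reach the same product, and the cold work-up near pH 5 keeps the ortho-hydroxyl from closing onto the allylic alcohol.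

Step 10
Reactants: 13 2-methylbenzene-1,3,5-triol
Product: 14 1-(2,4,6-trihydroxy-3-methylphenyl)ethan-1-one
Conditions: AcCl (1.1 equiv), AlCl3 (3.5 equiv), PhNO2/CH2Cl2, 0 to 40 °C; ice, 1 M HCl
Reagents that add atoms: acetyl chloride, CC(=O)Cl
Why: Friedel–Crafts C-acylation of the highly activated phloroglucinol occurs at one of its two equivalent unsubstituted carbons, and the acyl group introduced deactivates the ring against a second acylation.

Step 11
Reactants: 14 1-(2,4,6-trihydroxy-3-methylphenyl)ethan-1-one
Product: 15 1-(2,6-dihydroxy-4-methoxy-3-methylphenyl)ethan-1-one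
Conditions: Me2SO4 (1.0 equiv), K2CO3 (1.05 equiv), acetone, rt to 40 °C
Reagents that add atoms: dimethyl sulfate, COS(=O)(=O)OC
Why: Williamson-type O-methylation with one equivalent of dimethyl sulfate should pick the hydroxyl para to the acetyl group, which is the most acidic and the least shielded by hydrogen bonding to the carbonyl group.

Step 12
Reactants: 15 1-(2,6-dihydroxy-4-methoxy-3-methylphenyl)ethan-1-one
Product: 16 1-{3-[(dimethylamino)methyl]-2,6-dihydroxy-4-methoxy-5-methylphenyl}ethan-1-one
Conditions: 37% aq CH2O (1.1 equiv), 40% aq Me2NH (1.2 equiv), EtOH, 0 °C to rt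
Reagents that add atoms: formaldehyde, C=O; dimethylamine, CNC
Why: Mannich aminomethylation of an electron-rich phenol takes place at the only unsubstituted ring carbon, and since ring B then has no free position the Mannich base cannot condense with itself.

Step 13
Reactants: 12 1-{2,4,6-trihydroxy-3-[(2R)-2-hydroxy-3-methylbut-3-en-1-yl]phenyl}butan-1-one; 16 1-{3-[(dimethylamino)methyl]-2,6-dihydroxy-4-methoxy-5-methylphenyl}ethan-1-one
Product: 18 1-{3-[(3-acetyl-2,4-dihydroxy-6-methoxy-5-methylphenyl)methyl]-2,4,6-trihydroxy-5-[(2R)-2-hydroxy-3-methylbut-3-en-1-yl]phenyl}butan-1-one (CNP0388971.1), via ring B ortho-quinone methide 17 (not isolated)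
Conditions: 12 (1.2 equiv), 16 (1.0 equiv), 1,4-dioxane, reflux, Ar
Reagents that add atoms: none
Why: Thermal elimination of dimethylamine from the ortho-hydroxybenzylamine (retro-Mannich-type) gives ortho-quinone methide 17, which should be intercepted by conjugate addition of the single unsubstituted carbon of the phloroglucinol ring of 12 followed by rearomatisation (Friedel–Crafts-type benzylation), with the excess of 12 and the absence of any free position in ring B suppressing homodimers.

**Compound list**
1 | (R)-5-oxotetrahydrofuran-2-carboxylic acid | OC(=O)[C@H]1CCC(=O)O1 | starting material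
2 | (R)-5-oxotetrahydrofuran-2-carbonyl chloride | O=C(Cl)[C@H]1CCC(=O)O1 | intermediate
3 | (R)-5-acetyldihydrofuran-2(3H)-one | CC(=O)[C@H]1CCC(=O)O1 | intermediate
4 | (R)-5-(prop-1-en-2-yl)dihydrofuran-2(3H)-one | C=C(C)[C@H]1CCC(=O)O1 | intermediate
5 | (5R)-3-acetyl-5-(prop-1-en-2-yl)dihydrofuran-2(3H)-one | C=C(C)[C@H]1CC(C(C)=O)C(=O)O1 | intermediate
6 | ethyl 3-oxohexanoate | CCCC(=O)CC(=O)OCC | starting material
7 | ethyl 2-(2-propyl-1,3-dioxolan-2-yl)acetate | CCCC1(CC(=O)OCC)OCCO1 | intermediate
8 | N-methoxy-N-methyl-2-(2-propyl-1,3-dioxolan-2-yl)acetamide | CCCC1(CC(=O)N(C)OC)OCCO1 | intermediate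
9 | (5R)-3-[3-oxo-4-(2-propyl-1,3-dioxolan-2-yl)butanoyl]-5-(prop-1-en-2-yl)dihydrofuran-2(3H)-one | C=C(C)[C@H]1CC(C(=O)CC(=O)CC2(CCC)OCCO2)C(=O)O1 | intermediate
10 | (5R)-3-(3,5-dioxooctanoyl)-5-(prop-1-en-2-yl)dihydrofuran-2(3H)-one | C=C(C)[C@H]1CC(C(=O)CC(=O)CC(=O)CCC)C(=O)O1 | intermediate
11 | 2-butanoyl-4-[(2R)-2-hydroxy-3-methylbut-3-en-1-yl]cyclohexane-1,3,5-trione | C=C(C)[C@H](O)CC1C(=O)CC(=O)C(C(=O)CCC)C1=O | intermediate
12 | 1-{2,4,6-trihydroxy-3-[(2R)-2-hydroxy-3-methylbut-3-en-1-yl]phenyl}butan-1-one | C=C(C)[C@H](O)Cc1c(O)cc(O)c(C(=O)CCC)c1O | intermediate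
13 | 2-methylbenzene-1,3,5-triol | Cc1c(O)cc(O)cc1O | starting material
14 | 1-(2,4,6-trihydroxy-3-methylphenyl)ethan-1-one | CC(=O)c1c(O)cc(O)c(C)c1O | intermediate
15 | 1-(2,6-dihydroxy-4-methoxy-3-methylphenyl)ethan-1-one | CC(=O)c1c(O)cc(OC)c(C)c1O | intermediate
16 | 1-{3-[(dimethylamino)methyl]-2,6-dihydroxy-4-methoxy-5-methylphenyl}ethan-1-one | CC(=O)c1c(O)c(CN(C)C)c(OC)c(C)c1O | intermediate
17 | 2-acetyl-3-hydroxy-5-methoxy-4-methyl-6-methylidenecyclohexa-2,4-dien-1-one | C=C1C(=O)C(C(C)=O)=C(O)C(C)=C1OC | intermediate
18 | 1-{3-[(3-acetyl-2,4-dihydroxy-6-methoxy-5-methylphenyl)methyl]-2,4,6-trihydroxy-5-[(2R)-2-hydroxy-3-methylbut-3-en-1-yl]phenyl}butan-1-one (CNP0388971.1) | C=C(C)[C@H](O)Cc1c(O)c(Cc2c(O)c(C(C)=O)c(O)c(C)c2OC)c(O)c(C(=O)CCC)c1O | target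

**Step count and risks**

Total step count: 13. Longest linear sequence: 8 steps (steps 1, 2, 3, 4, 7, 8, 9, 13).

Steps most likely to fail:

1. Step 9 (Proposed new method). What may go wrong: methoxide may cleave the acyl chain from the alpha-acyl lactone by retro-Claisen attack at the C3 carbonyl faster than C6 closes onto C1, or the alkoxide released in the ring opening may add to the C3 carbonyl and dehydrate to a dihydrofuran before the ring aromatises. The fallback sets out from 4 and comes back at 12. It gives up the lactone as ester terminus in favour of an ordinary methyl ester with the alcohol silylated, so that the ring closure becomes the established Claisen cyclisation of an open-chain methyl 3,5,7-trioxoalkanoate. Lactone 4 is saponified with KOH (1 equiv, MeOH/H2O) to potassium (R)-4-hydroxy-5-methylhex-5-enoate F1. This is alkylated with MeI in DMF to methyl (R)-4-hydroxy-5-methylhex-5-enoate F2, which is silylated in the same flask (tBuMe2SiCl, imidazole) before it can relactonise, giving methyl (R)-4-[(tert-butyldimethylsilyl)oxy]-5-methylhex-5-enoate F3. Its lithium enolate is acetylated with N-methoxy-N-methylacetamide as in step 4 to methyl (4R)-2-acetyl-4-[(tert-butyldimethylsilyl)oxy]-5-methylhex-5-enoate F4. The dianion of F4 is acylated with 8 as in step 7 to methyl (4R)-4-[(tert-butyldimethylsilyl)oxy]-5-methyl-2-[3-oxo-4-(2-propyl-1,3-dioxolan-2-yl)butanoyl]hex-5-enoate F5. Pyridinium p-toluenesulfonate in wet acetone should then remove the ketal to give methyl (4R)-4-[(tert-butyldimethylsilyl)oxy]-2-(3,5-dioxooctanoyl)-5-methylhex-5-enoate F6. Mg(OMe)2 in MeOH at reflux should close ring A with loss of methanol to 1-{3-[(2R)-2-[(tert-butyldimethylsilyl)oxy]-3-methylbut-3-en-1-yl]-2,4,6-trihydroxyphenyl}butan-1-one F7, and Bu4NF buffered with AcOH in THF should release 12. The stereocentre is again the one bought with 1 and no bond to it is touched.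

2. Step 7. What may go wrong: the strongly basic terminal carbanion may deprotonate the alpha-methylene of amide 8 instead of adding to it, and the resulting amide enolate may open the dioxolane by beta-elimination, so that acylation stalls at partial conversion. The fallback sets out from 5 and 8 and comes back at 9; it replaces the acylation by an aldol addition followed by oxidation. Amide 8 is reduced with iBu2AlH (THF, −78 °C) to 2-(2-propyl-1,3-dioxolan-2-yl)acetaldehyde F8. The dianion of 5 should add to this aldehyde at −78 °C much faster than it deprotonates it, giving (5R)-3-[3-hydroxy-4-(2-propyl-1,3-dioxolan-2-yl)butanoyl]-5-(prop-1-en-2-yl)dihydrofuran-2(3H)-one F9 as a mixture of carbinol epimers. Dess–Martin oxidation of the secondary alcohol (CH2Cl2, NaHCO3, 0 °C) should then deliver 9.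

3. Step 13. What may go wrong: loss of dimethylamine may be slow at a temperature the allylic alcohol tolerates, and on prolonged heating the liberated amine may promote exchange of the methylene bridge, which would scramble the two halves into symmetrical dimers. The fallback sets out from 15 and comes back at 18; it is an amine-free dehydrative benzylation. Vilsmeier–Haack formylation of 15 (POCl3, DMF, then aqueous NaOAc) at its only free carbon gives 3-acetyl-2,4-dihydroxy-6-methoxy-5-methylbenzaldehyde F10. NaBH4 in EtOH at 0 °C should reduce the aldehyde in preference to the doubly chelated aryl ketone, giving 1-[2,6-dihydroxy-3-(hydroxymethyl)-4-methoxy-5-methylphenyl]ethan-1-one F11. Warming this benzylic alcohol with 12 (1.2 equiv) in aqueous dioxane containing catalytic AcOH (50 °C) should generate the same quinone methide 17 by loss of water and give 18.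

**Further compounds**
F1 | step 9 | potassium (R)-4-hydroxy-5-methylhex-5-enoate | C=C(C)[C@H](O)CCC(=O)[O-].[K+]
F2 | step 9 | methyl (R)-4-hydroxy-5-methylhex-5-enoate | C=C(C)[C@H](O)CCC(=O)OC
F3 | step 9 | methyl (R)-4-[(tert-butyldimethylsilyl)oxy]-5-methylhex-5-enoate | C=C(C)[C@H](O[Si](C)(C)C(C)(C)C)CCC(=O)OC
F4 | step 9 | methyl (4R)-2-acetyl-4-[(tert-butyldimethylsilyl)oxy]-5-methylhex-5-enoate | C=C(C)[C@H](O[Si](C)(C)C(C)(C)C)CC(C(C)=O)C(=O)OC
F5 | step 9 | methyl (4R)-4-[(tert-butyldimethylsilyl)oxy]-5-methyl-2-[3-oxo-4-(2-propyl-1,3-dioxolan-2-yl)butanoyl]hex-5-enoate | C=C(C)[C@H](O[Si](C)(C)C(C)(C)C)CC(C(=O)CC(=O)CC1(CCC)OCCO1)C(=O)OC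
F6 | step 9 | methyl (4R)-4-[(tert-butyldimethylsilyl)oxy]-2-(3,5-dioxooctanoyl)-5-methylhex-5-enoate | C=C(C)[C@H](O[Si](C)(C)C(C)(C)C)CC(C(=O)CC(=O)CC(=O)CCC)C(=O)OC
F7 | step 9 | 1-{3-[(2R)-2-[(tert-butyldimethylsilyl)oxy]-3-methylbut-3-en-1-yl]-2,4,6-trihydroxyphenyl}butan-1-one | C=C(C)[C@H](O[Si](C)(C)C(C)(C)C)Cc1c(O)cc(O)c(C(=O)CCC)c1O
F8 | step 7 | 2-(2-propyl-1,3-dioxolan-2-yl)acetaldehyde | CCCC1(CC=O)OCCO1
F9 | step 7 | (5R)-3-[3-hydroxy-4-(2-propyl-1,3-dioxolan-2-yl)butanoyl]-5-(prop-1-en-2-yl)dihydrofuran-2(3H)-one | C=C(C)[C@H]1CC(C(=O)CC(O)CC2(CCC)OCCO2)C(=O)O1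
F10 | step 13 | 3-acetyl-2,4-dihydroxy-6-methoxy-5-methylbenzaldehyde | CC(=O)c1c(O)c(C=O)c(OC)c(C)c1O
F11 | step 13 | 1-[2,6-dihydroxy-3-(hydroxymethyl)-4-methoxy-5-methylphenyl]ethan-1-one | CC(=O)c1c(O)c(CO)c(OC)c(C)c1O
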